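## Analysis of the target

The target is a daucane-type sesquiterpenoid diester built on a cis-fused 1,2,3,3a,4,7,8,8a-octahydroazulene. The five-membered ring is C1, C2, C3, C3a, C8a; the seven-membered ring is C3a, C4 to C8, C8a, with a C5=C6 double bond that carries the C6 methyl group. There are six stereocentres, (2S,3R,3aR,4S,8S,8aS): C2 (acetate), C3 (tertiary alcohol bearing isopropyl), C3a (H), C4 (4-hydroxybenzoate), C8 (free secondary alcohol) and C8a (quaternary, methyl). Taking the face of the C8a methyl as β, the 3a-H, the C8 hydroxyl, the C2 acetate and the C3 hydroxyl are β, while the C4 aroyloxy group and the isopropyl group are α. The 2,3-diol unit is therefore cis and lies on the convex face of the bicycle. Sensitive points are the allylic ester at C4 (ionisation, acyl transfer), the acetate beside a free tertiary hydroxyl, the free phenol, and the C3–O/C4–O 1,3-relationship, which becomes a retro-aldol and elimination liability whenever C4 is a ketone. The difficulty lies in the contiguous C3–C3a–C8a array with two fully substituted carbons, and in five oxygen functions in four different states that must be told apart. The plan rests on one feature: C3 is bonded to C3a, and the next atom, C4, carries oxygen. A carbenoid at C3 can therefore add across a C3a=C4 alkene, which makes C3–C3a for good and C3–C4 for a while, and the surplus C3–C4 bond can then be cleaved by an oxygen nucleophile arriving at C4.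

## Retrosynthetic reasoning

**Esters and protecting groups.** Target 37 is traced to bis-silyl ether 36 (both Si–O bonds cut last), 36 to diol 35 (C2–O acyl bond), 35 to acetonide 34 (acetal C–O bonds), and 34 to allylic alcohol 30 and acid 33 (C4–O acyl bond). The two esters are the most fragile functions, so they enter at the end. The secondary/tertiary difference in 35 directs the acetate to C2, and the silyl groups keep C8–OH and the phenol out of both acylations.

**C4 carbinol and C5=C6 alkene.** Alcohol 30 comes from enone 29 by carbonyl reduction, and 29 from ketone 27 by removal of the C5 and C6 hydrogens. A C4 ketone is the one intermediate from which both the trisubstituted alkene and the C4 configuration can be derived, so the C6 methyl stereocentre carried up to that point is deliberately sacrificial. Ketone 27 comes from alcohol 26, which comes from acetate 25.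

**The 2,3-diol.** The two C–O bonds at C2 and C3 of 24 (protected as 25) are cut back to the C2=C3 alkene of 23. A syn-dihydroxylation from the convex face gives the cis-diol with both hydroxyls β. Alkene 23 is traced through enol triflate 22 to ketone 21, so that the double bond is placed by enolisation towards the more substituted α-carbon.

**The C4–O bond.** In 21 the C4–O bond is disconnected and C3–C4 is reconnected, which leads to cyclopropyl ketone 20. In the forward direction an oxygen nucleophile opens the ketone-activated cyclopropane at C4. This puts oxygen on C4 and returns C3 as an enolisable CH.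

**Key disconnection.** In 20 the bonds C3–C3a and C3–C4 are cut together, which gives diazoketone 19. The forward step is an intramolecular carbenoid addition to the C3a=C4 alkene. Nowhere else can two rings and the C3–C3a bond be made in one step from a monocycle, and the tether leaves no choice about the ring fusion. What remains is a cycloheptene with only two stereocentres that matter, C8 and C8a.

**Diazoketone.** The diazo group of 19 is traced to the methylene of ketone 17. Ketone 17 is cut at C2–C3 into Weinreb amide 15 and isobutyl Grignard reagent 16, and 15 comes from ester 14.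

**Quaternary C8a.** The C8a–C1 bond of 14 is cut as a [3,3] retron, which gives allylic alcohol 11 and orthoester 12. The forward rearrangement transfers the configuration of the carbinol to C8a across the face of the ring, so the crowded quaternary centre is made intramolecularly.

**Cycloheptene.** Alcohol 11 comes from enone 10 by reduction. The C3a=C8a double bond of 10 is cut by ring-closing metathesis to dienone 9. Dienone 9 is cut at C4–C3a into Weinreb amide 7 and vinyl Grignard reagent 8.

**Acyclic chain.** Amide 7 is traced through silyl ether 6 to carbinol 5, whose C8 stereocentre comes from enantioselective reduction of enone 4. Enone 4 is cut at C8–C8a into amide 2 and isopropenyl Grignard reagent 3, and 2 comes from hemiester 1, which supplies C4 to C8 and the C6 methyl.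

**Aroyl unit.** Acid 33 comes from 4-hydroxybenzoic acid 31 by silylation.

## Alternatives that were turned down

**Alternative 1:** The disconnection cuts C1–C2 and C3a–C8a, and the seven-membered ring arises from a six-membered one. In the forward step a thionium ion at C2, released from a dithioacetal by a thiophilic sulfonium salt, adds to the CH2 end of an isopropenyl group. The tertiary cation at C8a is then quenched by a 1,2-shift of C3a away from the silyloxy carbon C8, which gives the cis-fused ketone A1 (C8 ketone, C2 methylthio, C4=C5 alkene).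
- For: two C–C bonds, the quaternary C8a and the cis fusion arise in one cationic cascade, without a metal carbenoid and without a sacrificial bond. On bond-forming economy this is stronger than the chosen plan.
- Against: A1 has its functionality in the wrong places for this target. The alkene is C4=C5 and C4 has no oxygen, so an allylic oxidation with transposition is needed on a ring where several allylic positions compete. The sulfide must become the 2,3-cis-diol through a sulfoxide elimination whose direction (towards C1 or C3) is not controlled, and the later dihydroxylation must distinguish C2=C3 from the ring alkene. The C8 ketone needs a stereoselective reduction next to the quaternary centre.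
- Comparison: the chosen route is longer before its key step, but it places oxygen on C4 by the same bond cleavage that completes the key sequence, and it oxidises C2/C3 at a stage where no second alkene is present.

**Alternative 2:** The disconnection cuts C3a–C8a by ring contraction. In the forward step the silyl ketene acetal of the eleven-membered lactone precursor of A2 (acyl carbon C3, ring oxygen on C2, alkene C1=C8a) undergoes a [3,3] shift to the cycloheptene acid A2, which carries the C8a methyl/vinyl centre and the C3a carboxyl.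
- For: A2 already has C4–O, C8–O, the C5=C6 alkene and the correct configuration at C3a, C4, C8 and C8a. Only the five-membered ring is missing, and closing it between C2 and C3 by a carbonyl coupling could deliver the diol directly. In economy after the key step, and in avoiding redox corrections at C4, it is clearly stronger than the chosen strategy.
- Against: everything depends on a strained eleven-membered lactone holding two trisubstituted alkenes of defined geometry. Its assembly and lactonisation are long. The C3a/C8a relationship depends on the boat or chair preference of a transannular transition state and on ketene acetal geometry, neither of which the structure fixes. The ester enolate carries a β-alkoxy group at C4 that can eliminate.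
- Comparison: the chosen strategy gives up that convergence of functionality in exchange for a precursor made by standard reactions and a key step whose stereochemistry is dictated by the tether.

**Alternative 3:** The disconnection cuts C1–C8a and C3–C3a, a (3+2) annulation onto enone 10, which the chosen route also passes through. In the forward step a strong Lewis acid activates 10, and the CH2 end of allenylsilane A3 adds to the β-carbon C8a. Silicon shifts to the central carbon, and the vinyl cation is captured by the enolate carbon C3a, giving A4 (C2–SiMe3, C3–isopropyl, C4 ketone).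
- For: it is the most convergent plan. Both ring bonds form in one step, addition anti to the C8 silyl ether would set C8a correctly, and the C4 carbonyl needed later is already present. In step count it would beat the chosen route by a wide margin.
- Against: C8a is the β-carbon of a β,β-disubstituted enone flanked by a silyloxy-bearing carbon. This is the least favourable case for an intermolecular conjugate addition that must create a quaternary centre, and the γ-silyloxy enone is exposed to a strong Lewis acid. The tetrasubstituted vinylsilane must then be protodesilylated and dihydroxylated while C3a–H sits between the alkene and the C4 ketone (epimerisation, conjugation). C3–OH would be β to that ketone from the outset.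
- Comparison: the chosen plan builds C8a by an intramolecular sigmatropic shift and C3–C3a by an intramolecular carbenoid addition, both insensitive to the crowding at C8a, and it keeps C4 at the alcohol level until the diol is masked.

Key step: step 13

**Remarks and assumptions**

- Azulene numbering is used for all bicyclic compounds. β is the face carrying the C8a methyl group and α the opposite face. TBSO stands for (tert-butyldimethylsilyl)oxy.
- Hemiester 1 is taken as the purchasable enantiopure compound. It is the hemiester that enantioselective methanolysis of 3-methylglutaric anhydride delivers.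
- Where a step creates a centre that is erased later (C3 in 21, C4 in 21 to 26), the epimer expected from the mechanism is drawn. The other epimer would converge.

## Route

Step 1
Reactants: 1 methyl hydrogen (R)-3-methylglutarate
Product: 2 methyl (3R)-5-[methoxy(methyl)amino]-3-methyl-5-oxopentanoate
Conditions: MeNHOMe·HCl, EDC·HCl, DMAP (cat.), Et3N, CH2Cl2, 0 °C to rt
Reagents that add atoms: N,O-dimethylhydroxylamine hydrochloride, CNOC.Cl
Why: Carbodiimide-mediated amide formation (Weinreb amide synthesis) takes place at the free acid only; the methyl ester is untouched and the stereocentre (later C6) is not at an acidic position.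

Step 2
Reactants: 2 methyl (3R)-5-[methoxy(methyl)amino]-3-methyl-5-oxopentanoate; 3 isopropenylmagnesium bromide
Product: 4 methyl (3R)-3,6-dimethyl-5-oxohept-6-enoate
Conditions: THF, −40 to −10 °C; inverse quench into cold aq. NH4Cl
Reagents that add atoms: none
Why: Weinreb ketone synthesis: the chelated magnesium adduct survives until work-up, so the enone is never exposed to the Grignard reagent, and the chelating amide reacts faster than the methyl ester at low temperature.

Step 3
Reactants: 4 methyl (3R)-3,6-dimethyl-5-oxohept-6-enoate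
Product: 5 methyl (3R,5S)-5-hydroxy-3,6-dimethylhept-6-enoate
Conditions: (R)-2-methyl-CBS-oxazaborolidine (20 mol%), catecholborane, toluene, −78 °C
Reagents that add atoms: none
Why: Corey–Bakshi–Shibata reduction: the α-methylvinyl group acts as the large substituent, so the (R)-catalyst should give the (5S)-carbinol (later C8) under reagent control; the ester and the 1,1-disubstituted alkene are inert to catecholborane at −78 °C.

Step 4
Reactants: 5 methyl (3R,5S)-5-hydroxy-3,6-dimethylhept-6-enoate
Product: 6 methyl (3R,5S)-5-(TBSO)-3,6-dimethylhept-6-enoate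
Conditions: TBSOTf, 2,6-lutidine, CH2Cl2, −78 °C
Reagents that add atoms: tert-butyldimethylsilyl trifluoromethanesulfonate, CC(C)(C)[Si](C)(C)OS(=O)(=O)C(F)(F)F
Why: Silylation of the secondary allylic alcohol with the silyl triflate is fast at low temperature and is run directly on crude 5, so that δ-lactonisation onto the ester cannot compete.

Step 5
Reactants: 6 methyl (3R,5S)-5-(TBSO)-3,6-dimethylhept-6-enoate
Product: 7 (3R,5S)-5-(TBSO)-N-methoxy-N,3,6-trimethylhept-6-enamide
Conditions: MeNHOMe·HCl, i-PrMgCl, THF, −20 to 0 °C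
Reagents that add atoms: N,O-dimethylhydroxylamine hydrochloride, CNOC.Cl
Why: Direct aminolysis of the methyl ester by the magnesium amide of N,O-dimethylhydroxylamine (ester to Weinreb amide); the silyl ether and alkene do not react.

Step 6
Reactants: 7 (3R,5S)-5-(TBSO)-N-methoxy-N,3,6-trimethylhept-6-enamide; 8 vinylmagnesium bromide
Product: 9 (5R,7S)-7-(TBSO)-5,8-dimethylnona-1,8-dien-3-one
Conditions: THF, −78 to 0 °C; inverse quench into cold 1 M HCl
Reagents that add atoms: none
Why: Weinreb ketone synthesis; the acidic inverse quench protonates the liberated amine before it can add to the vinyl ketone, and the dienone is used at once.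

Step 7
Reactants: 9 (5R,7S)-7-(TBSO)-5,8-dimethylnona-1,8-dien-3-one
Product: 10 (4S,6R)-4-(TBSO)-3,6-dimethylcyclohept-2-en-1-one
Conditions: second-generation Grubbs catalyst (5 mol%), CH2Cl2 (5 mM), 40 °C
Reagents that add atoms: none
Why: Ring-closing metathesis between the vinyl ketone and the 1,1-disubstituted alkene closes the seven-membered ring as the trisubstituted enone with loss of ethene; high dilution suppresses dimerisation.

Step 8
Reactants: 10 (4S,6R)-4-(TBSO)-3,6-dimethylcyclohept-2-en-1-one
Product: 11 (1S,4S,6S)-4-(TBSO)-3,6-dimethylcyclohept-2-en-1-ol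
Conditions: (R)-2-methyl-CBS-oxazaborolidine (20 mol%), catecholborane, toluene, −78 °C
Reagents that add atoms: none
Why: Corey–Bakshi–Shibata 1,2-reduction of the cyclic enone with the alkenyl side as the large group; the (R)-catalyst should give the (1S)-alcohol, hydroxyl trans to the silyloxy group. This carbinol serves only to relay chirality in step 9.

Step 9
Reactants: 11 (1S,4S,6S)-4-(TBSO)-3,6-dimethylcyclohept-2-en-1-ol; 12 triethyl orthoacetate
Product: 14 ethyl 2-[(1S,5S,7S)-7-(TBSO)-1,5-dimethylcyclohept-2-en-1-yl]acetate, via mixed ketene acetal 13 (not isolated)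
Conditions: 12 as solvent, EtCO2H (10 mol%), 140 °C, EtOH distilled off
Reagents that add atoms: none
Why: Johnson–Claisen rearrangement: orthoester exchange and loss of ethanol give ketene acetal 13, whose [3,3] shift is suprafacial. The new C–C bond therefore forms at the methyl-bearing alkene carbon on the face the C–O bond leaves, anti to the neighbouring silyloxy group, which sets quaternary C8a (S, methyl cis to the silyloxy group) and moves the alkene to C3a=C4.

Step 10
Reactants: 14 ethyl 2-[(1S,5S,7S)-7-(TBSO)-1,5-dimethylcyclohept-2-en-1-yl]acetate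
Product: 15 2-[(1S,5S,7S)-7-(TBSO)-1,5-dimethylcyclohept-2-en-1-yl]-N-methoxy-N-methylacetamide
Conditions: MeNHOMe·HCl, i-PrMgCl, THF, −10 °C to rt
Reagents that add atoms: N,O-dimethylhydroxylamine hydrochloride, CNOC.Cl
Why: Ester to Weinreb amide as in step 5; the neopentyl-type ester is slower, so the mixture is allowed to reach room temperature.

Step 11
Reactants: 15 2-[(1S,5S,7S)-7-(TBSO)-1,5-dimethylcyclohept-2-en-1-yl]-N-methoxy-N-methylacetamide; 16 isobutylmagnesium bromide
Product: 17 1-[(1S,5S,7S)-7-(TBSO)-1,5-dimethylcyclohept-2-en-1-yl]-4-methylpentan-2-one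
Conditions: THF, 0 °C to rt; aq. NH4Cl
Reagents that add atoms: none
Why: Weinreb ketone synthesis; the chelated adduct stops the reaction at the ketone stage and forms the C2–C3 bond with the isopropyl group in place.

Step 12
Reactants: 17 1-[(1S,5S,7S)-7-(TBSO)-1,5-dimethylcyclohept-2-en-1-yl]-4-methylpentan-2-one
Product: 19 3-diazo-1-[(1S,5S,7S)-7-(TBSO)-1,5-dimethylcyclohept-2-en-1-yl]-4-methylpentan-2-one, via trifluoroacetyl ketone 18 (not isolated)
Conditions: LiN(SiMe3)2, THF, −78 °C; CF3CO2CH2CF3; dil. HCl work-up; then MsN3, Et3N, H2O (1 equiv), MeCN, rt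
Reagents that add atoms: methanesulfonyl azide, CS(=O)(=O)N=[N+]=[N-]; 2,2,2-trifluoroethyl trifluoroacetate, FC(F)(F)COC(=O)C(F)(F)F (supplies the trifluoroacetyl group of 18 only)
Why: Deacylative (detrifluoroacetylative) diazo transfer: kinetic deprotonation should occur at the isobutyl CH2 and not at the neopentyl CH2 next to quaternary C8a, so only C3 is activated; the sulfonyl azide then transfers N2 and the trifluoroacetyl group leaves as the sulfonamide.

Step 13
Reactants: 19 3-diazo-1-[(1S,5S,7S)-7-(TBSO)-1,5-dimethylcyclohept-2-en-1-yl]-4-methylpentan-2-one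
Product: 20 cyclopropyl ketone (3aβ-H)-8β-(TBSO)-3-isopropyl-6β,8aβ-dimethyl-3,4-cycloperhydroazulen-2-one (C3–C4 bond on the α face)
Conditions: Rh2(O2CCPh3)4 (1 mol%), CH2Cl2, −78 to 0 °C, slow addition of 19
Reagents that add atoms: none
Why: Loss of N2 at the dirhodium centre gives an electrophilic rhodium carbenoid at C3, which adds to the C3a=C4 alkene in a concerted, asynchronous [2+1] process; the closest known reaction type is the rhodium-catalysed intramolecular cyclopropanation of 1-diazohex-5-en-2-ones to bicyclo[3.1.0]hexan-2-ones. The cyclopentanone (C3, C2, C1, C8a, C3a) closes in the 5-exo sense, because C3 bonds to the proximal alkene carbon C3a through a three-atom tether, and the cyclopropane (C3, C3a, C4) closes as the C3–C4 bond forms in the same event. C3a and C4 keep the cis geometry of the ring alkene (stereospecific syn addition), and the tether from C8a allows the carbenoid to reach only the α face of the alkene, so the ring fusion must be cis with 3a-H and the C8a methyl both β. C3 has no freedom either: its bonds to C3a and C4 lie on the α face and the carbonyl bridge completes the five-membered ring, which leaves isopropyl exo. The step needs chemoselectivity for cyclopropanation over 1,2-hydride shift from the isopropyl methine (which would give an enone) and over 1,5-insertion into the C8–H bond. The bulky triphenylacetate ligands and the low temperature slow the hydride shift, the alkene is held within bonding distance of the carbenoid, and the C8–H bond is shielded by the silyl ether and the quaternary C8a.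

Step 14
Reactants: 20 cyclopropyl ketone (3aβ-H)-8β-(TBSO)-3-isopropyl-6β,8aβ-dimethyl-3,4-cycloperhydroazulen-2-one
Product: 21 (3aβ-H)-8β-(TBSO)-3β-isopropyl-6β,8aβ-dimethyl-2-oxodecahydroazulen-4β-yl acetate
Conditions: AcOH, TsOH·H2O (0.2 equiv), 40 °C
Reagents that add atoms: acetic acid, CC(=O)O
Why: Acid-catalysed homoconjugate addition to a cyclopropyl ketone: in the bicyclo[3.1.0]hexan-2-one unit the exocyclic C3–C4 bond, not the ring-fusion C3–C3a bond, is aligned with the carbonyl π system, and C4 is less hindered than the neopentyl-type C3a. Acetic acid should therefore attack C4 from the β face with inversion while the C2/C3 enol ketonises, which returns C3 as a CH; the configurations at C3 and C4 are erased in steps 15 and 20.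

Step 15
Reactants: 21 (3aβ-H)-8β-(TBSO)-3β-isopropyl-6β,8aβ-dimethyl-2-oxodecahydroazulen-4β-yl acetate
Product: 22 4β-acetoxy-8β-(TBSO)-3-isopropyl-6β,8aβ-dimethyl-1,3aβ,4,5,6,7,8,8a-octahydroazulen-2-yl trifluoromethanesulfonate
Conditions: Tf2O, 2,6-di-tert-butyl-4-methylpyridine, CH2Cl2, 0 °C to rt
Reagents that add atoms: trifluoromethanesulfonic anhydride, O=S(=O)(OS(=O)(=O)C(F)(F)F)C(F)(F)F
Why: Enol triflate formation with triflic anhydride and a hindered pyridine goes through the O-triflyl carbenium ion and gives mainly the more substituted enol triflate, here C2=C3; amide bases are avoided because kinetic deprotonation would go to C1. The acetate and the silyl ether are inert.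

Step 16
Reactants: 22 4β-acetoxy-8β-(TBSO)-3-isopropyl-6β,8aβ-dimethyl-1,3aβ,4,5,6,7,8,8a-octahydroazulen-2-yl trifluoromethanesulfonate
Product: 23 8β-(TBSO)-3-isopropyl-6β,8aβ-dimethyl-1,3aβ,4,5,6,7,8,8a-octahydroazulen-4β-yl acetate
Conditions: Pd(OAc)2 (5 mol%), PPh3 (10 mol%), HCO2H, n-Bu3N, DMF, 60 °C
Reagents that add atoms: none
Why: Palladium-catalysed formate reduction of an enol triflate: oxidative addition to zerovalent palladium, formate exchange, decarboxylation and reductive elimination replace OTf by H without moving the double bond; the acetate is homoallylic and cannot ionise.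

Step 17
Reactants: 23 8β-(TBSO)-3-isopropyl-6β,8aβ-dimethyl-1,3aβ,4,5,6,7,8,8a-octahydroazulen-4β-yl acetate
Product: 24 (3aβ-H)-8β-(TBSO)-2β,3β-dihydroxy-3α-isopropyl-6β,8aβ-dimethyldecahydroazulen-4β-yl acetate
Conditions: OsO4 (5 mol%), NMO, acetone–H2O, rt
Reagents that add atoms: osmium tetroxide, O=[Os](=O)(=O)=O (catalytic carrier of both oxygen atoms); N-methylmorpholine N-oxide, C[N+]1([O-])CCOCC1; water, O
Why: Osmium-catalysed syn-dihydroxylation of the only alkene. OsO4 should approach the convex β face of the cis-fused bicycle, anti to the allylic C3a–C4 bond and the seven-membered ring, so both hydroxyls come out β; this sets C2 (S) and C3 (R) with isopropyl α.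

Step 18
Reactants: 24 (3aβ-H)-8β-(TBSO)-2β,3β-dihydroxy-3α-isopropyl-6β,8aβ-dimethyldecahydroazulen-4β-yl acetate
Product: 25 (3aβ-H)-8β-(TBSO)-2β,3β-(isopropylidenedioxy)-3α-isopropyl-6β,8aβ-dimethyldecahydroazulen-4β-yl acetate
Conditions: Me2C(OMe)2, PPTS (cat.), CH2Cl2, rt
Reagents that add atoms: 2,2-dimethoxypropane, COC(C)(C)OC
Why: Acid-catalysed transketalisation closes a dioxolane on the cis-diol; this masks the tertiary hydroxyl before C4 becomes a ketone, where a free C3–OH would invite retro-aldol cleavage.

Step 19
Reactants: 25 (3aβ-H)-8β-(TBSO)-2β,3β-(isopropylidenedioxy)-3α-isopropyl-6β,8aβ-dimethyldecahydroazulen-4β-yl acetate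
Product: 26 (3aβ-H)-8β-(TBSO)-2β,3β-(isopropylidenedioxy)-3α-isopropyl-6β,8aβ-dimethyldecahydroazulen-4β-ol
Conditions: K2CO3, MeOH, 40 °C
Reagents that add atoms: none
Why: Base-catalysed transesterification removes the only ester; the acetonide and the hindered silyl ether are stable to carbonate in methanol.

Step 20
Reactants: 26 (3aβ-H)-8β-(TBSO)-2β,3β-(isopropylidenedioxy)-3α-isopropyl-6β,8aβ-dimethyldecahydroazulen-4β-ol
Product: 27 (3aβ-H)-8β-(TBSO)-2β,3β-(isopropylidenedioxy)-3α-isopropyl-6β,8aβ-dimethyldecahydroazulen-4-one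
Conditions: Dess–Martin periodinane, pyridine, CH2Cl2, 0 °C to rt
Reagents that add atoms: none
Why: Dess–Martin oxidation of the hindered secondary alcohol under buffered, non-basic conditions, so the C3a centre α to the new ketone is not epimerised and the β-oxygen at C3 is not eliminated.

Step 21
Reactants: 27 (3aβ-H)-8β-(TBSO)-2β,3β-(isopropylidenedioxy)-3α-isopropyl-6β,8aβ-dimethyldecahydroazulen-4-one
Product: 29 (3aβ-H)-8β-(TBSO)-2β,3β-(isopropylidenedioxy)-3α-isopropyl-6,8aβ-dimethyl-2,3,3a,7,8,8a-hexahydroazulen-4(1H)-one, via trimethylsilyl enol ether 28 (not isolated)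
Conditions: LiN(i-Pr)2, TMSCl, THF, −78 °C; then Pd(OAc)2 (1.1 equiv), MeCN, rt
Reagents that add atoms: chlorotrimethylsilane, C[Si](C)(C)Cl (supplies the silyl group of 28 only; no atoms remain in 29)
Why: Saegusa–Ito dehydrogenation: kinetic deprotonation occurs at the C5 methylene rather than the hindered C3a methine, the enolate is trapped as the C4=C5 silyl enol ether 28, and Pd(OAc)2 gives an oxa-π-allyl palladium species that loses the C6 hydrogen by β-hydride elimination. This forms the C5=C6 enone and removes the C6 stereocentre.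

Step 22
Reactants: 29 (3aβ-H)-8β-(TBSO)-2β,3β-(isopropylidenedioxy)-3α-isopropyl-6,8aβ-dimethyl-2,3,3a,7,8,8a-hexahydroazulen-4(1H)-one
Product: 30 (3aβ-H)-8β-(TBSO)-2β,3β-(isopropylidenedioxy)-3α-isopropyl-6,8aβ-dimethyl-1,2,3,3a,4,7,8,8a-octahydroazulen-4α-ol
Conditions: NaBH4, CeCl3·7H2O, MeOH, −78 to −40 °C
Reagents that add atoms: none
Why: Luche 1,2-reduction of the enone. Hydride is expected to reach C4 from the β face, the side of the 3a-H, because the α face is screened by the fully substituted C3 with its isopropyl group; this gives the 4α-alcohol (4S).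

Step 23
Reactants: 31 4-hydroxybenzoic acid
Product: 33 4-[(tert-butyldimethylsilyl)oxy]benzoic acid, via bis-silylated benzoate 32 (not isolated)
Conditions: TBSCl (2.5 equiv), imidazole, DMF, rt; then K2CO3, THF–MeOH–H2O, rt; citric acid work-up
Reagents that add atoms: tert-butyldimethylsilyl chloride, CC(C)(C)[Si](C)(C)Cl
Why: Both the phenol and the acid are silylated, and the much more labile silyl ester is then hydrolysed selectively under mild carbonate conditions, which leaves the aryl silyl ether.

Step 24
Reactants: 30 (3aβ-H)-8β-(TBSO)-2β,3β-(isopropylidenedioxy)-3α-isopropyl-6,8aβ-dimethyl-1,2,3,3a,4,7,8,8a-octahydroazulen-4α-ol; 33 4-[(tert-butyldimethylsilyl)oxy]benzoic acid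
Product: 34 (3aβ-H)-8β-(TBSO)-2β,3β-(isopropylidenedioxy)-3α-isopropyl-6,8aβ-dimethyl-1,2,3,3a,4,7,8,8a-octahydroazulen-4α-yl 4-(TBSO)benzoate
Conditions: EDC·HCl, DMAP (2 equiv), CH2Cl2, rt
Reagents that add atoms: none
Why: Steglich esterification (carbodiimide activation, DMAP acyl transfer) acylates the allylic alcohol with retention at C4; no other free hydroxyl is present.

Step 25
Reactants: 34 (3aβ-H)-8β-(TBSO)-2β,3β-(isopropylidenedioxy)-3α-isopropyl-6,8aβ-dimethyl-1,2,3,3a,4,7,8,8a-octahydroazulen-4α-yl 4-(TBSO)benzoate
Product: 35 (3aβ-H)-8β-(TBSO)-2β,3β-dihydroxy-3α-isopropyl-6,8aβ-dimethyl-1,2,3,3a,4,7,8,8a-octahydroazulen-4α-yl 4-(TBSO)benzoate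
Conditions: AcOH–H2O–THF (3:1:1), 45 °C
Reagents that add atoms: none
Why: Mild aqueous acid hydrolyses the dioxolane; the aryl silyl ether is acid-stable, the C8 silyl ether is secondary and next to a quaternary carbon and so hydrolyses much more slowly, and acetic acid does not ionise the allylic ester.

Step 26
Reactants: 35 (3aβ-H)-8β-(TBSO)-2β,3β-dihydroxy-3α-isopropyl-6,8aβ-dimethyl-1,2,3,3a,4,7,8,8a-octahydroazulen-4α-yl 4-(TBSO)benzoate
Product: 36 (3aβ-H)-2β-acetoxy-8β-(TBSO)-3β-hydroxy-3α-isopropyl-6,8aβ-dimethyl-1,2,3,3a,4,7,8,8a-octahydroazulen-4α-yl 4-(TBSO)benzoate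
Conditions: Ac2O, pyridine, DMAP (cat.), CH2Cl2, 0 °C to rt
Reagents that add atoms: acetic anhydride, CC(=O)OC(C)=O
Why: DMAP-catalysed acetylation takes place at the secondary C2 hydroxyl only; the tertiary C3 hydroxyl is too hindered to react and the other two hydroxyls are still silylated.

Step 27
Reactants: 36 (3aβ-H)-2β-acetoxy-8β-(TBSO)-3β-hydroxy-3α-isopropyl-6,8aβ-dimethyl-1,2,3,3a,4,7,8,8a-octahydroazulen-4α-yl 4-(TBSO)benzoate
Product: 37 (2S,3R,3aR,4S,8S,8aS)-2-acetoxy-3,8-dihydroxy-6,8a-dimethyl-3-(propan-2-yl)-1,2,3,3a,4,7,8,8a-octahydroazulen-4-yl 4-hydroxybenzoate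
Conditions: HF·pyridine, pyridine, THF, 0 °C to rt
Reagents that add atoms: none
Why: Fluoride cleaves the aryl and the alkyl silyl ether under buffered, weakly acidic conditions that neither hydrolyse nor migrate the acetate and the aroyl ester.

## Compound list

1 | methyl hydrogen (R)-3-methylglutarate, (3R)-5-methoxy-3-methyl-5-oxopentanoic acid | OC(=O)C[C@@H](C)CC(=O)OC | starting material
2 | methyl (3R)-5-[methoxy(methyl)amino]-3-methyl-5-oxopentanoate | CON(C)C(=O)C[C@@H](C)CC(=O)OC | intermediate
3 | isopropenylmagnesium bromide | C=C(C)[Mg]Br | starting material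
4 | methyl (3R)-3,6-dimethyl-5-oxohept-6-enoate | C=C(C)C(=O)C[C@@H](C)CC(=O)OC | intermediate
5 | methyl (3R,5S)-5-hydroxy-3,6-dimethylhept-6-enoate | C=C(C)[C@@H](O)C[C@@H](C)CC(=O)OC | intermediate
6 | methyl (3R,5S)-5-[(tert-butyldimethylsilyl)oxy]-3,6-dimethylhept-6-enoate | C=C(C)[C@@H](O[Si](C)(C)C(C)(C)C)C[C@@H](C)CC(=O)OC | intermediate
7 | (3R,5S)-5-[(tert-butyldimethylsilyl)oxy]-N-methoxy-N,3,6-trimethylhept-6-enamide | C=C(C)[C@@H](O[Si](C)(C)C(C)(C)C)C[C@@H](C)CC(=O)N(C)OC | intermediate
8 | vinylmagnesium bromide | C=C[Mg]Br | starting material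
9 | (5R,7S)-7-[(tert-butyldimethylsilyl)oxy]-5,8-dimethylnona-1,8-dien-3-one | C=C(C)[C@@H](O[Si](C)(C)C(C)(C)C)C[C@@H](C)CC(=O)C=C | intermediate
10 | (4S,6R)-4-[(tert-butyldimethylsilyl)oxy]-3,6-dimethylcyclohept-2-en-1-one | CC1=CC(=O)C[C@H](C)C[C@@H]1O[Si](C)(C)C(C)(C)C | intermediate
11 | (1S,4S,6S)-4-[(tert-butyldimethylsilyl)oxy]-3,6-dimethylcyclohept-2-en-1-ol | CC1=C[C@@H](O)C[C@H](C)C[C@@H]1O[Si](C)(C)C(C)(C)C | intermediate
12 | triethyl orthoacetate | CCOC(C)(OCC)OCC | starting material
13 | mixed ketene acetal, the 1-ethoxyvinyl ether of 11 (configuration as in 11) | C=C(OCC)O[C@@H]1C=C(C)[C@@H](O[Si](C)(C)C(C)(C)C)C[C@@H](C)C1 | intermediate (not isolated)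
14 | ethyl 2-[(1S,5S,7S)-7-[(tert-butyldimethylsilyl)oxy]-1,5-dimethylcyclohept-2-en-1-yl]acetate | CCOC(=O)C[C@]1(C)[C@@H](O[Si](C)(C)C(C)(C)C)C[C@@H](C)CC=C1 | intermediate
15 | 2-[(1S,5S,7S)-7-[(tert-butyldimethylsilyl)oxy]-1,5-dimethylcyclohept-2-en-1-yl]-N-methoxy-N-methylacetamide | CON(C)C(=O)C[C@]1(C)[C@@H](O[Si](C)(C)C(C)(C)C)C[C@@H](C)CC=C1 | intermediate
16 | isobutylmagnesium bromide | CC(C)C[Mg]Br | starting material
17 | 1-[(1S,5S,7S)-7-[(tert-butyldimethylsilyl)oxy]-1,5-dimethylcyclohept-2-en-1-yl]-4-methylpentan-2-one | CC(C)CC(=O)C[C@]1(C)[C@@H](O[Si](C)(C)C(C)(C)C)C[C@@H](C)CC=C1 | intermediate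
18 | trifluoroacetyl ketone, the 3-(trifluoroacetyl) derivative of 17 (carbon between the carbonyls configurationally labile, present as enol/enolate) | CC(C)C(C(=O)C(F)(F)F)C(=O)C[C@]1(C)[C@@H](O[Si](C)(C)C(C)(C)C)C[C@@H](C)CC=C1 | intermediate (not isolated)
19 | 3-diazo-1-[(1S,5S,7S)-7-[(tert-butyldimethylsilyl)oxy]-1,5-dimethylcyclohept-2-en-1-yl]-4-methylpentan-2-one | CC(C)C(=[N+]=[N-])C(=O)C[C@]1(C)[C@@H](O[Si](C)(C)C(C)(C)C)C[C@@H](C)CC=C1 | intermediate
20 | cyclopropyl ketone: (3aβ-H)-8β-(TBSO)-3-isopropyl-6β,8aβ-dimethyl-3,4-cycloperhydroazulen-2-one, cyclopropane C3–C3a–C4 on the α face (tricyclo[5.3.0.0(2,10)]decan-9-one core) | O=C1C[C@]2(C)[C@@H](O[Si](C)(C)C(C)(C)C)C[C@@H](C)C[C@H]3[C@@H]2[C@@]13C(C)C | intermediate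
21 | (3aβ-H)-8β-(TBSO)-3β-isopropyl-6β,8aβ-dimethyl-2-oxodecahydroazulen-4β-yl acetate | O=C1C[C@]2(C)[C@@H](O[Si](C)(C)C(C)(C)C)C[C@@H](C)C[C@@H](OC(C)=O)[C@@H]2[C@H]1C(C)C | intermediate
22 | 4β-acetoxy-8β-(TBSO)-3-isopropyl-6β,8aβ-dimethyl-1,3aβ,4,5,6,7,8,8a-octahydroazulen-2-yl trifluoromethanesulfonate | CC(C)C1=C(OS(=O)(=O)C(F)(F)F)C[C@]2(C)[C@@H](O[Si](C)(C)C(C)(C)C)C[C@@H](C)C[C@@H](OC(C)=O)[C@H]12 | intermediate
23 | 8β-(TBSO)-3-isopropyl-6β,8aβ-dimethyl-1,3aβ,4,5,6,7,8,8a-octahydroazulen-4β-yl acetate | CC(C)C1=CC[C@]2(C)[C@@H](O[Si](C)(C)C(C)(C)C)C[C@@H](C)C[C@@H](OC(C)=O)[C@H]12 | intermediate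
24 | (3aβ-H)-8β-(TBSO)-2β,3β-dihydroxy-3α-isopropyl-6β,8aβ-dimethyldecahydroazulen-4β-yl acetate | O[C@H]1C[C@]2(C)[C@@H](O[Si](C)(C)C(C)(C)C)C[C@@H](C)C[C@@H](OC(C)=O)[C@@H]2[C@]1(O)C(C)C | intermediate
25 | 2β,3β-O-isopropylidene acetal of 24 | CC1(C)O[C@H]2C[C@]3(C)[C@@H](O[Si](C)(C)C(C)(C)C)C[C@@H](C)C[C@@H](OC(C)=O)[C@@H]3[C@]2(O1)C(C)C | intermediate
26 | (3aβ-H)-8β-(TBSO)-2β,3β-(isopropylidenedioxy)-3α-isopropyl-6β,8aβ-dimethyldecahydroazulen-4β-ol | CC1(C)O[C@H]2C[C@]3(C)[C@@H](O[Si](C)(C)C(C)(C)C)C[C@@H](C)C[C@@H](O)[C@@H]3[C@]2(O1)C(C)C | intermediate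
27 | (3aβ-H)-8β-(TBSO)-2β,3β-(isopropylidenedioxy)-3α-isopropyl-6β,8aβ-dimethyldecahydroazulen-4-one | CC1(C)O[C@H]2C[C@]3(C)[C@@H](O[Si](C)(C)C(C)(C)C)C[C@@H](C)CC(=O)[C@@H]3[C@]2(O1)C(C)C | intermediate
28 | trimethylsilyl enol ether of 27 (C4=C5, OSiMe3 on C4) | CC1(C)O[C@H]2C[C@]3(C)[C@@H](O[Si](C)(C)C(C)(C)C)C[C@@H](C)C=C(O[Si](C)(C)C)[C@@H]3[C@]2(O1)C(C)C | intermediate (not isolated)
29 | (3aβ-H)-8β-(TBSO)-2β,3β-(isopropylidenedioxy)-3α-isopropyl-6,8aβ-dimethyl-2,3,3a,7,8,8a-hexahydroazulen-4(1H)-one | CC1(C)O[C@H]2C[C@]3(C)[C@@H](O[Si](C)(C)C(C)(C)C)CC(C)=CC(=O)[C@@H]3[C@]2(O1)C(C)C | intermediate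
30 | (3aβ-H)-8β-(TBSO)-2β,3β-(isopropylidenedioxy)-3α-isopropyl-6,8aβ-dimethyl-1,2,3,3a,4,7,8,8a-octahydroazulen-4α-ol | CC1(C)O[C@H]2C[C@]3(C)[C@@H](O[Si](C)(C)C(C)(C)C)CC(C)=C[C@H](O)[C@@H]3[C@]2(O1)C(C)C | intermediate
31 | 4-hydroxybenzoic acid | OC(=O)c1ccc(O)cc1 | starting material
32 | tert-butyldimethylsilyl 4-[(tert-butyldimethylsilyl)oxy]benzoate | CC(C)(C)[Si](C)(C)OC(=O)c1ccc(O[Si](C)(C)C(C)(C)C)cc1 | intermediate (not isolated)
33 | 4-[(tert-butyldimethylsilyl)oxy]benzoic acid | CC(C)(C)[Si](C)(C)Oc1ccc(cc1)C(=O)O | intermediate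
34 | (3aβ-H)-8β-(TBSO)-2β,3β-(isopropylidenedioxy)-3α-isopropyl-6,8aβ-dimethyl-1,2,3,3a,4,7,8,8a-octahydroazulen-4α-yl 4-(TBSO)benzoate | CC1(C)O[C@H]2C[C@]3(C)[C@@H](O[Si](C)(C)C(C)(C)C)CC(C)=C[C@H](OC(=O)c4ccc(O[Si](C)(C)C(C)(C)C)cc4)[C@@H]3[C@]2(O1)C(C)C | intermediate
35 | (3aβ-H)-8β-(TBSO)-2β,3β-dihydroxy-3α-isopropyl-6,8aβ-dimethyl-1,2,3,3a,4,7,8,8a-octahydroazulen-4α-yl 4-(TBSO)benzoate | O[C@H]1C[C@]2(C)[C@@H](O[Si](C)(C)C(C)(C)C)CC(C)=C[C@H](OC(=O)c3ccc(O[Si](C)(C)C(C)(C)C)cc3)[C@@H]2[C@]1(O)C(C)C | intermediate
36 | (3aβ-H)-2β-acetoxy-8β-(TBSO)-3β-hydroxy-3α-isopropyl-6,8aβ-dimethyl-1,2,3,3a,4,7,8,8a-octahydroazulen-4α-yl 4-(TBSO)benzoate | CC(=O)O[C@H]1C[C@]2(C)[C@@H](O[Si](C)(C)C(C)(C)C)CC(C)=C[C@H](OC(=O)c3ccc(O[Si](C)(C)C(C)(C)C)cc3)[C@@H]2[C@]1(O)C(C)C | intermediate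
37 | (2S,3R,3aR,4S,8S,8aS)-2-acetoxy-3,8-dihydroxy-6,8a-dimethyl-3-(propan-2-yl)-1,2,3,3a,4,7,8,8a-octahydroazulen-4-yl 4-hydroxybenzoate | CC(=O)O[C@H]1C[C@]2(C)[C@@H](O)CC(C)=C[C@H](OC(=O)c3ccc(O)cc3)[C@@H]2[C@]1(O)C(C)C | target

## Step count and least certain steps

Total step count: 27. Longest linear sequence: 26 steps (steps 1 to 22 and 24 to 27); step 23 is a one-step side branch.

**Step 13 (key step).** The carbenoid may rearrange by 1,2-hydride shift from the isopropyl methine before it reaches the alkene, or insert into the C8–H bond that lies cis to the side chain, because an acceptor carbenoid with a tertiary β-hydrogen is short-lived and unselective. The fallback removes the β-hydrogen. It sets out from Weinreb amide 15, which with 2-methylallylmagnesium chloride gives the β,γ-unsaturated ketone F1. Direct diazo transfer (4-acetamidobenzenesulfonyl azide, DBU, MeCN, 0 °C) at the doubly activated methylene gives the vinyl diazoketone F2. Rh2(OAc)4 turns F2 into a donor–acceptor vinylcarbenoid, which cannot undergo hydride shift and adds intramolecularly to the alkene to give the isopropenyl cyclopropyl ketone F3. Hydrogenation of the 1,1-disubstituted alkene with H2 and RhCl(PPh3)3 then rejoins the route at 20.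

**Step 14.** Ionisation at C4 may be followed by proton loss instead of capture by acetic acid, the ring-fusion bond C3–C3a may be cleaved in competition, or the C8 silyl ether may be lost in the acidic medium. The fallback sets out from 20, which is reduced with NaBH4 to the cyclopropyl carbinol F4. F4 is left in acetic acid with a trace of TsOH at room temperature, where the cyclopropylcarbinyl cation at C2 forms far more readily than the protonated ketone opens. Acetate again enters at C4 anti to the breaking C3–C4 bond, and the C2=C3 alkene forms directly (cyclopropylcarbinyl to homoallyl rearrangement). The route is rejoined at 23, and steps 15 and 16 are not needed.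

**Step 15.** Regioselectivity may be poor: proton loss from the accessible C1 methylene can compete with loss of the hindered C3–H, giving the C1=C2 triflate. The fallback fixes the double bond by the position of a leaving group. It sets out from 21, whose acid-catalysed bromination (pyridinium tribromide, AcOH), running through the more substituted enol, gives the 3-bromo ketone F5. NaBH4 reduces F5 to the bromohydrin F6, and zinc in acetic acid effects reductive 1,2-elimination, which rejoins the route at 23.

**Step 22.** Facial selectivity may be poor: if the ring folds so that the C8a methyl shields the β face, hydride arrives from the α face and the 4β-alcohol results. The fallback uses that epimer. The 4β-alcohol F9, obtained from 29, is esterified with acid 33 under Mitsunobu conditions (PPh3, diisopropyl azodicarboxylate), which forms the ester with inversion at C4 and rejoins the route at 34 in place of step 24.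

**Step 8.** Catalyst control may be overridden by the bias of the ring (the bulky silyloxy group 1,4 to the carbonyl), leading to the cis-alcohol. The fallback accepts substrate control. It sets out from 10, which is reduced with NaBH4 and CeCl3·7H2O to the cis-alcohol F7. Mitsunobu reaction with 4-nitrobenzoic acid inverts the carbinol to the ester F8, and methanolysis (K2CO3, MeOH) rejoins the route at 11.

## Further compounds

F1 | step 13 | 1-[(1S,5S,7S)-7-[(tert-butyldimethylsilyl)oxy]-1,5-dimethylcyclohept-2-en-1-yl]-4-methylpent-4-en-2-one | C=C(C)CC(=O)C[C@]1(C)[C@@H](O[Si](C)(C)C(C)(C)C)C[C@@H](C)CC=C1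
F2 | step 13 | 3-diazo-1-[(1S,5S,7S)-7-[(tert-butyldimethylsilyl)oxy]-1,5-dimethylcyclohept-2-en-1-yl]-4-methylpent-4-en-2-one | C=C(C)C(=[N+]=[N-])C(=O)C[C@]1(C)[C@@H](O[Si](C)(C)C(C)(C)C)C[C@@H](C)CC=C1
F3 | step 13 | 3-isopropenyl analogue of 20: (3aβ-H)-8β-(TBSO)-6β,8aβ-dimethyl-3-(prop-1-en-2-yl)-3,4-cycloperhydroazulen-2-one | O=C1C[C@]2(C)[C@@H](O[Si](C)(C)C(C)(C)C)C[C@@H](C)C[C@H]3[C@@H]2[C@@]13C(C)=C
F4 | step 14 | cyclopropyl carbinol: 2α-alcohol from 20 (hydride anti to the cyclopropane; either C2 epimer serves) | O[C@@H]1C[C@]2(C)[C@@H](O[Si](C)(C)C(C)(C)C)C[C@@H](C)C[C@H]3[C@@H]2[C@@]13C(C)C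
F5 | step 15 | (3aβ-H)-3β-bromo-8β-(TBSO)-3α-isopropyl-6β,8aβ-dimethyl-2-oxodecahydroazulen-4β-yl acetate | O=C1C[C@]2(C)[C@@H](O[Si](C)(C)C(C)(C)C)C[C@@H](C)C[C@@H](OC(C)=O)[C@@H]2[C@]1(Br)C(C)C
F6 | step 15 | (3aβ-H)-3β-bromo-8β-(TBSO)-2β-hydroxy-3α-isopropyl-6β,8aβ-dimethyldecahydroazulen-4β-yl acetate (either C2 epimer serves) | O[C@H]1C[C@]2(C)[C@@H](O[Si](C)(C)C(C)(C)C)C[C@@H](C)C[C@@H](OC(C)=O)[C@@H]2[C@]1(Br)C(C)C
F7 | step 8 | (1R,4S,6S)-4-[(tert-butyldimethylsilyl)oxy]-3,6-dimethylcyclohept-2-en-1-ol | CC1=C[C@H](O)C[C@H](C)C[C@@H]1O[Si](C)(C)C(C)(C)C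
F8 | step 8 | 4-nitrobenzoate of 11 | CC1=C[C@@H](OC(=O)c2ccc(cc2)[N+](=O)[O-])C[C@H](C)C[C@@H]1O[Si](C)(C)C(C)(C)C
F9 | step 22 | 4β-epimer of 30 | CC1(C)O[C@H]2C[C@]3(C)[C@@H](O[Si](C)(C)C(C)(C)C)CC(C)=C[C@@H](O)[C@@H]3[C@]2(O1)C(C)C
A1 | alternative 1 | cis-fused 3-isopropyl-6,8a-dimethyl-2-(methylthio)hexahydroazulen-8-one with a C4=C5 alkene | CS[C@H]1C[C@]2(C)C(=O)C[C@@H](C)C=C[C@@H]2[C@@H]1C(C)C
A2 | alternative 2 | cycloheptene carboxylic acid with cis carboxyl (on C3a) and vinyl (on C8a) groups | C=C[C@]1(C)[C@@H](O[Si](C)(C)C(C)(C)C)CC(C)=C[C@H](OCc2ccc(OC)cc2)[C@@H]1C(=O)O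
A3 | alternative 3 | trimethyl(4-methylpenta-1,2-dien-3-yl)silane | C=C=C(C(C)C)[Si](C)(C)C
A4 | alternative 3 | cis-fused 3-isopropyl-2-(trimethylsilyl)cyclopentene on the cycloheptanone (C4 ketone, C8 silyl ether) | CC(C)C1=C([Si](C)(C)C)C[C@]2(C)[C@@H](O[Si](C)(C)C(C)(C)C)C[C@@H](C)CC(=O)[C@H]12
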